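## Structural features

The target 18 is a 3,7-dioxabicyclo[3.3.0]octane (furofuran) in which two tetrahydrofuran rings, ring A (C1–C2–O3–C4–C5) and ring B (C5–C6–O7–C8–C1), are cis-fused through the C1–C5 bond. Four contiguous stereocentres run along C2–C1–C5–C6; C1 is a fully substituted, oxygen-bearing fusion carbon that carries the acetate, and both aryl groups lie on the convex face, (1S,2R,5R,6S). The two aryl groups differ in one O-substituent only: the C2 aryl is a free phenol (guaiacyl), the C6 aryl is fully methylated (veratryl). Both benzylic C–O bonds (C2–O3, C6–O7) are fragile: acid ionises them to quinoid cations, which would epimerise C2 or C6, and they can be hydrogenolysed. The tertiary acetate must be distinguished from the phenol, and as long as C8 carries a free hydroxyl an acetyl group on O1 could shift to O8. The real difficulty is the oxygenated quaternary C1 flanked by three stereocentres, together with the need to tell apart two nearly identical aryl rings. The key step uses that small difference: once the phenol is acylated, C6 is the only benzylic position on an electron-rich arene, so in 15 an oxidant can take hydride from the C6 methylene and the C8 hydroxyl on C1 becomes O7 of ring B.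

## Logic of the disconnections

18 ⇒ 17. The phenolic O–acetyl bond is traced back. The guaiacyl ring has to be electron-poor when ring B is closed, and an aryl acetate is the one ester a secondary amine cleaves at 0 °C. The gain is that the group that protects the key step leaves in one mild operation. The forward step must spare the tertiary C1 acetate.

17 ⇒ 16. The C1–O acetyl bond is cut. Placing the tertiary acetate last means O8 is already locked in ring B, so no 1,2-acyl shift is possible. The gain is a single ester in 16. The demand is acylation of a hindered tertiary alcohol without any acid that would ionise C2–O3 or C6–O7.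

16 ⇒ 15. The C6–O7 bond is cut and ring B opens. C6 becomes the plain methylene of a 3,4-dimethoxybenzyl group and the C6 stereocentre disappears; the bicycle is reduced to a monocyclic tetrahydrofuran diol. The forward step needs site-selective oxidation of C6–H over C2–H, closure with the aryl on the convex face, and no second oxidation of the product.

15 ⇒ 14. The O8–Si bond is restored. Masking O8 keeps the primary hydroxyl out of the phenol acetylation. The forward step is a desilylation that must leave the aryl acetate alone.

14 ⇒ 13. The phenolic O–acetyl bond is cut. The acetate can only be placed after the hydride and enolate steps. The forward step must acylate the phenol and not the tertiary C1 hydroxyl.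

13 ⇒ 12. The phenolic O–benzyl bond is restored, because a benzyl ether survives alkoxide, hydride and amide bases. The forward hydrogenolysis must not cleave the cyclic benzylic C2–O3 bond.

12 ⇒ 10. C4 is returned to the carbonyl level. This makes C5 enolisable, so the C5–C6 bond can be made by alkylation. The forward reduction of the lactone to the cyclic ether must proceed through the C4 oxocarbenium ion without ionising the benzylic C2–O3 bond.

10 ⇒ 8 + 9. The C5–C6 bond is cut. This removes the C5 stereocentre and the whole veratryl unit, which arrives as 9. The forward alkylation must take place on the face opposite to the C1 oxygen and the C2 aryl.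

8 ⇒ 7. The O8–Si bond is cut. The silyl ether limits the alkylation to a dianion, keeps O8 away from the C4 oxocarbenium ion in the reduction, and makes the later acetylation unambiguous. The forward step must silylate the primary and not the tertiary hydroxyl.

7 ⇒ 5 (through 6). The C2–O3 bond is cut and the C1 oxygen and O3 are traced to an epoxide and an ester. Both stereocentres of ring A then derive from one reagent-controlled epoxidation of an E-alkene. The forward step needs oxygen delivery to one alkene face and attack of the ester oxygen on C2 with inversion, which places the aryl cis to the C1 hydroxyl.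

5 ⇒ 4. C8 is returned to the ester level. The demand is reduction of the conjugated methyl ester in the presence of the tert-butyl ester.

4 ⇒ 3. The tert-butyl O–C bond is cut. It distinguishes the two carboxyl carbons (C4 and C8) and gives C4 an ester that can lose its alkyl group as an alkene in step 4.

3 ⇒ 1 + 2. The C1=C2 double bond is cut. Both partners are commercial, and the condensation gives the E-alkene and two differentiated carboxyl groups in one step. The forward step must give the geometry with the aryl cis to the CH2CO2H arm.

## Other disconnections considered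

Alternative 1: The cut is the C2–O3 bond of ring A in A1 (the same compound as 7). It leads back to the spiro-epoxy lactone A2 and the benzylidene lactone A3, which would come from 3 by reduction of the conjugated ester and lactonisation. In the forward step hydroxide opens the lactone of A2, the C4 carboxylate attacks the benzylic epoxide carbon C2 from the rear, and the epoxide oxygen remains as the C1 hydroxyl.
- In its favour: the stereochemical logic (E-alkene, epoxide, inversion at C2) is the same as in step 4, so on structure and mechanism it is the equal of the chosen plan. On step economy it is the better by one step up to A1, because no tert-butyl ester is needed.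
- Against it: A3 has no hydroxyl to direct oxygen delivery, so the absolute configuration would rest on a chiral dioxirane alone. By analogy with (E)-β-methylstyrene, the less accessible enantiomer of the fructose-derived ketone would be required. A3 is a β,γ-unsaturated lactone that could isomerise to the butenolide in the basic medium, and the alkoxide freed on saponification could enter a Payne rearrangement.
- Comparison: this cut builds only ring A. The C5–C6 bond, two stereocentres and ring B are still missing, so it precedes the closure of ring B and cannot replace it.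

Alternative 2: The cut is the C1–C5 bond, which turns both rings into the eight-membered keto enol ether A5. In the forward step a Lewis acid activates the C1 ketone, enol ether carbon C5 attacks C1 across the ring, and Et3SiH reduces the C4 oxocarbenium ion to give A4.
- In its favour: one step would form a C–C bond, both rings and the C1 and C5 stereocentres, with the cis fusion enforced by geometry and the C1 hydroxyl delivered directly. In bond-forming power this is the better of the two key steps. The tail after A4 (acetylation, hydrogenolysis) is equal in length to the tail after 16.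
- Against it: A5 needs an eight-membered ring closure, and its C2 and C6 stereocentres would each have to come from a separate asymmetric step. C2 of A5 is benzylic and α to the ketone, so it could epimerise. The Lewis acid meets two electron-rich benzylic ethers, and the silane could reduce the activated ketone before the transannular attack. The relation of C1/C5 to C2/C6 would depend on the conformation of the medium ring, not on a simple rule.
- Comparison: the chosen plan forms less in its key step but controls each stereocentre by a separate, predictable element. Overall step economy would probably not be better, because of the effort to reach A5.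

Alternative 3: The cut is O3 (bonds C4–O3 and O3–C2) of lactone A6, back to the cis-fused cyclobutanone A7, and then C1–C2 and C4–C5 to the aryl ketene A9 and the silyl enol ether A8. In the forward step a peracid adds to the C4 carbonyl of A7 and the benzylic carbon C2 migrates to oxygen with retention.
- In its favour: the cycloaddition would build both C–C bonds at the quaternary C1 and three stereocentres from the single stereocentre of A8. In C–C bond economy this is the better plan. The face of A8 anti to the C6 aryl is the one the target needs. The lactone-to-ether reduction after A6 is the same operation as step 7, so on that point the two are equal.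
- Against it: ketene cycloadditions place the larger ketene substituent on the concave face, so the C2 epimer of A7 would be expected and would need base equilibration α to the ketone. Electron-rich monoaryl ketenes dimerise readily. In the oxygen insertion two methine carbons (C2 and C5) compete to migrate. After A6 the route still needs C4 reduction, removal of a hindered tertiary silyl ether, acetylation and debenzylation, a longer tail than the two steps after 16.
- Comparison: shorter in C–C bond construction, but less secure in the C2 configuration and in regiocontrol than the chosen plan.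

Key step: step 11

Remark: the numbering C1–C8 of the 3,7-dioxabicyclo[3.3.0]octane core is used for all intermediates, including the open-chain ones.
Remark: 15, 16 and 18 carry the same spatial arrangement at C1, C2 and C5; only the CIP descriptors change with the substituents.
Remark: 9 is assumed to be purchased and used fresh, because it decomposes on storage.

## Route

Step 1
Reactants: 1 4-(benzyloxy)-3-methoxybenzaldehyde (O-benzylvanillin); 2 dimethyl succinate
Product: 3 (3E)-4-[4-(benzyloxy)-3-methoxyphenyl]-3-(methoxycarbonyl)but-3-enoic acid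
Conditions: NaOMe, MeOH, reflux; then aq. HCl
Reagents that add atoms: none
Why: Stobbe condensation: aldol addition of the succinate enolate, lactonisation and base-induced ring opening give the E-arylidene half-ester, with the aryl cis to the CH2CO2H arm. Only the non-conjugated carboxyl is set free as the acid, which differentiates C4 from C8.

Step 2
Reactants: 3 (3E)-4-[4-(benzyloxy)-3-methoxyphenyl]-3-(methoxycarbonyl)but-3-enoic acid
Product: 4 4-tert-butyl 1-methyl (2E)-2-{[4-(benzyloxy)-3-methoxyphenyl]methylidene}butanedioate
Conditions: t-BuOC(=NH)CCl3, cat. BF3·OEt2, CH2Cl2–cyclohexane, rt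
Reagents that add atoms: tert-butyl 2,2,2-trichloroacetimidate, CC(C)(C)OC(=N)C(Cl)(Cl)Cl
Why: Acid-catalysed tert-butylation of the carboxylic acid by the trichloroacetimidate. No base is present, so the alkene cannot migrate out of conjugation.

Step 3
Reactants: 4 4-tert-butyl 1-methyl (2E)-2-{[4-(benzyloxy)-3-methoxyphenyl]methylidene}butanedioate
Product: 5 tert-butyl (3E)-4-[4-(benzyloxy)-3-methoxyphenyl]-3-(hydroxymethyl)but-3-enoate
Conditions: iBu2AlH (2.2 equiv), CH2Cl2, −78 °C; aq. potassium sodium tartrate
Reagents that add atoms: none
Why: 1,2-Reduction of the conjugated methyl ester to the allylic alcohol by the aluminium hydride. The hindered tert-butyl ester should react much more slowly at −78 °C, and the alkene geometry is retained.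

Step 4
Reactants: 5 tert-butyl (3E)-4-[4-(benzyloxy)-3-methoxyphenyl]-3-(hydroxymethyl)but-3-enoate
Product: 7 (4S,5R)-5-[4-(benzyloxy)-3-methoxyphenyl]-4-hydroxy-4-(hydroxymethyl)oxolan-2-one, via epoxy alcohol 6 (not isolated)
Conditions: Ti(OiPr)4 (0.1 equiv), L-(+)-diisopropyl tartrate (0.12 equiv), t-BuOOH, 4 Å MS, CH2Cl2, −25 °C; aqueous work-up; then camphorsulfonic acid (cat.), CH2Cl2, 0 °C
Reagents that add atoms: tert-butyl hydroperoxide, CC(C)(C)OO
Why: Sharpless asymmetric epoxidation of the allylic alcohol; L-(+)-tartrate is the enantiomer that converts (E)-2-substituted cinnamyl alcohols into (2S,3S)-epoxy alcohols, which sets C1. Acid then lets the ester carbonyl oxygen open the epoxide at the benzylic carbon C2 from the rear in a five-membered lactonisation, with loss of the tert-butyl group as 2-methylpropene. The inversion at C2 places the aryl cis to the C1 hydroxyl.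

Step 5
Reactants: 7 (4S,5R)-5-[4-(benzyloxy)-3-methoxyphenyl]-4-hydroxy-4-(hydroxymethyl)oxolan-2-one
Product: 8 (4S,5R)-5-[4-(benzyloxy)-3-methoxyphenyl]-4-{[(tert-butyldimethylsilyl)oxy]methyl}-4-hydroxyoxolan-2-one
Conditions: t-BuMe2SiCl, imidazole, DMF, 0 °C
Reagents that add atoms: tert-butyldimethylsilyl chloride, CC(C)(C)[Si](C)(C)Cl
Why: Silylation of the primary C8 hydroxyl; the tertiary C1 hydroxyl is too hindered to react under these conditions.

Step 6
Reactants: 8 (4S,5R)-5-[4-(benzyloxy)-3-methoxyphenyl]-4-{[(tert-butyldimethylsilyl)oxy]methyl}-4-hydroxyoxolan-2-one; 9 4-(bromomethyl)-1,2-dimethoxybenzene (3,4-dimethoxybenzyl bromide)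
Product: 10 (3R,4S,5R)-5-[4-(benzyloxy)-3-methoxyphenyl]-4-{[(tert-butyldimethylsilyl)oxy]methyl}-3-(3,4-dimethoxybenzyl)-4-hydroxyoxolan-2-one
Conditions: LiN(iPr)2 (2.3 equiv), THF–DMPU, −78 °C; then 9, −78 → −40 °C
Reagents that add atoms: none
Why: Alkylation of the β-hydroxy lactone dianion (Fráter–Seebach type). The new C5–C6 bond should form on the face opposite to the lithium alkoxide on C1 and to the C2 aryl, both of which sit on the same side, so the benzyl group ends cis to the C8 arm. The alkoxide cannot leave as a β-leaving group, which prevents elimination.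

Step 7
Reactants: 10 (3R,4S,5R)-5-[4-(benzyloxy)-3-methoxyphenyl]-4-{[(tert-butyldimethylsilyl)oxy]methyl}-3-(3,4-dimethoxybenzyl)-4-hydroxyoxolan-2-one
Product: 12 (2R,3S,4S)-2-[4-(benzyloxy)-3-methoxyphenyl]-3-{[(tert-butyldimethylsilyl)oxy]methyl}-4-(3,4-dimethoxybenzyl)oxolan-3-ol, via lactol 11 (not isolated)
Conditions: iBu2AlH (2.5 equiv), CH2Cl2, −78 °C; then Et3SiH, BF3·OEt2, −78 → −40 °C
Reagents that add atoms: none
Why: Partial reduction of the lactone to the aluminium lactolate, then ionic hydrogenation: BF3·OEt2 forms the cyclic C4 oxocarbenium ion and Et3SiH reduces it. No stereocentre is formed, and the low temperature is chosen so that the lactol ionises well before the benzylic C2–O3 bond.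

Step 8
Reactants: 12 (2R,3S,4S)-2-[4-(benzyloxy)-3-methoxyphenyl]-3-{[(tert-butyldimethylsilyl)oxy]methyl}-4-(3,4-dimethoxybenzyl)oxolan-3-ol
Product: 13 (2R,3S,4S)-3-{[(tert-butyldimethylsilyl)oxy]methyl}-4-(3,4-dimethoxybenzyl)-2-(4-hydroxy-3-methoxyphenyl)oxolan-3-ol
Conditions: H2 (1 atm), Pd/C, EtOAc, rt, short reaction time
Reagents that add atoms: none
Why: Hydrogenolysis of the aryl benzyl ether, which is much faster than cleavage of the hindered cyclic benzylic ether at C2; the silyl ether is inert.

Step 9
Reactants: 13 (2R,3S,4S)-3-{[(tert-butyldimethylsilyl)oxy]methyl}-4-(3,4-dimethoxybenzyl)-2-(4-hydroxy-3-methoxyphenyl)oxolan-3-ol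
Product: 14 4-[(2R,3S,4S)-3-{[(tert-butyldimethylsilyl)oxy]methyl}-4-(3,4-dimethoxybenzyl)-3-hydroxyoxolan-2-yl]-2-methoxyphenyl acetate
Conditions: Ac2O, pyridine, 0 °C → rt
Reagents that add atoms: acetic anhydride, CC(=O)OC(C)=O
Why: Acetylation of the phenol; without an acyl-transfer catalyst the tertiary alcohol does not react, and O8 is silylated. The acetate makes the guaiacyl ring electron-poor for step 11.

Step 10
Reactants: 14 4-[(2R,3S,4S)-3-{[(tert-butyldimethylsilyl)oxy]methyl}-4-(3,4-dimethoxybenzyl)-3-hydroxyoxolan-2-yl]-2-methoxyphenyl acetate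
Product: 15 4-[(2R,3S,4S)-4-(3,4-dimethoxybenzyl)-3-hydroxy-3-(hydroxymethyl)oxolan-2-yl]-2-methoxyphenyl acetate
Conditions: HF·pyridine, THF–pyridine, 0 °C → rt
Reagents that add atoms: none
Why: Fluoride-induced desilylation under buffered, non-basic conditions, which an aryl acetate tolerates.

Step 11
Reactants: 15 4-[(2R,3S,4S)-4-(3,4-dimethoxybenzyl)-3-hydroxy-3-(hydroxymethyl)oxolan-2-yl]-2-methoxyphenyl acetate
Product: 16 4-[(1S,2R,5R,6S)-6-(3,4-dimethoxyphenyl)-1-hydroxy-3,7-dioxabicyclo[3.3.0]octan-2-yl]-2-methoxyphenyl acetate
Conditions: DDQ (1.1 equiv), 4 Å MS, CH2Cl2 (anhydrous), 0 °C → rt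
Reagents that add atoms: none
Why: DDQ forms a charge-transfer complex with the 3,4-dimethoxyphenyl ring of 15 and removes hydride (electron transfer, then hydrogen-atom transfer) from the C6 methylene, giving a benzylic cation that the 4-methoxy group stabilises as a para-quinoid oxocarbenium ion. The C8 hydroxyl adds to C6 and forms the C6–O7 bond; the closest known reaction type is the DDQ-mediated oxidative cyclisation of electron-rich arylalkanes with a pendant alcohol to 2-aryl tetrahydrofurans, the same event as oxidative cleavage of methoxybenzyl ethers. Ring B closes in a 5-exo-trig mode with respect to the exocyclic C6=C(aryl) bond of the cation. The new stereocentre C6 is set by allylic 1,3-strain in the cation: H5 lies in the aryl plane, O7 arrives from the C1 side, and the aryl therefore ends on the convex face, trans to C4. The step needs site selectivity for C6–H over the benzylic ether C2–H, and the substrate provides it because the dimethoxyarene is far easier to oxidise than the acetylated guaiacyl ring. The tertiary C1 hydroxyl cannot compete because it would have to form an oxetane, and the trans arrangement of the C2 aryl and the C5 benzyl group rules out a Friedel–Crafts closure. One equivalent of oxidant, exclusion of water and precipitation of the hydroquinone should limit a second oxidation at C6 of 16 and acid-induced epimerisation.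

Step 12
Reactants: 16 4-[(1S,2R,5R,6S)-6-(3,4-dimethoxyphenyl)-1-hydroxy-3,7-dioxabicyclo[3.3.0]octan-2-yl]-2-methoxyphenyl acetate
Product: 17 (1S,2R,5R,6S)-2-(4-acetoxy-3-methoxyphenyl)-6-(3,4-dimethoxyphenyl)-3,7-dioxabicyclo[3.3.0]octan-1-yl acetate
Conditions: Ac2O, Et3N, DMAP, CH2Cl2, rt → 40 °C
Reagents that add atoms: acetic anhydride, CC(=O)OC(C)=O
Why: DMAP-catalysed acyl transfer to the tertiary alcohol under basic conditions, which do not ionise the benzylic ethers. O8 is now an ether, so the new acetate cannot migrate.

Step 13
Reactants: 17 (1S,2R,5R,6S)-2-(4-acetoxy-3-methoxyphenyl)-6-(3,4-dimethoxyphenyl)-3,7-dioxabicyclo[3.3.0]octan-1-yl acetate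
Product: 18 (1S,2R,5R,6S)-6-(3,4-dimethoxyphenyl)-2-(4-hydroxy-3-methoxyphenyl)-3,7-dioxabicyclo[3.3.0]octan-1-yl acetate (CNP0107105.1)
Conditions: pyrrolidine (1.5 equiv), CH2Cl2, 0 °C
Reagents that add atoms: none
Why: Chemoselective aminolysis: the aryl acetate has a phenoxide leaving group and is unhindered, whereas the tertiary alkyl acetate is hindered and has a poor leaving group, so only the phenol should be set free.

## Compound list

1 | 4-(benzyloxy)-3-methoxybenzaldehyde (O-benzylvanillin) | COc1cc(C=O)ccc1OCc1ccccc1 | starting material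
2 | dimethyl succinate | COC(=O)CCC(=O)OC | starting material
3 | (3E)-4-[4-(benzyloxy)-3-methoxyphenyl]-3-(methoxycarbonyl)but-3-enoic acid | COC(=O)/C(CC(=O)O)=C/c1ccc(OCc2ccccc2)c(OC)c1 | intermediate
4 | 4-tert-butyl 1-methyl (2E)-2-{[4-(benzyloxy)-3-methoxyphenyl]methylidene}butanedioate | COC(=O)/C(CC(=O)OC(C)(C)C)=C/c1ccc(OCc2ccccc2)c(OC)c1 | intermediate
5 | tert-butyl (3E)-4-[4-(benzyloxy)-3-methoxyphenyl]-3-(hydroxymethyl)but-3-enoate | OC/C(CC(=O)OC(C)(C)C)=C/c1ccc(OCc2ccccc2)c(OC)c1 | intermediate
6 | tert-butyl 2-[(2S,3S)-3-[4-(benzyloxy)-3-methoxyphenyl]-2-(hydroxymethyl)oxiran-2-yl]acetate | COc1cc([C@@H]2O[C@]2(CO)CC(=O)OC(C)(C)C)ccc1OCc1ccccc1 | intermediate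
7 | (4S,5R)-5-[4-(benzyloxy)-3-methoxyphenyl]-4-hydroxy-4-(hydroxymethyl)oxolan-2-one | COc1cc([C@H]2OC(=O)C[C@@]2(CO)O)ccc1OCc1ccccc1 | intermediate
8 | (4S,5R)-5-[4-(benzyloxy)-3-methoxyphenyl]-4-{[(tert-butyldimethylsilyl)oxy]methyl}-4-hydroxyoxolan-2-one | COc1cc([C@H]2OC(=O)C[C@@]2(CO[Si](C)(C)C(C)(C)C)O)ccc1OCc1ccccc1 | intermediate
9 | 4-(bromomethyl)-1,2-dimethoxybenzene (3,4-dimethoxybenzyl bromide) | COc1ccc(CBr)cc1OC | starting material
10 | (3R,4S,5R)-5-[4-(benzyloxy)-3-methoxyphenyl]-4-{[(tert-butyldimethylsilyl)oxy]methyl}-3-(3,4-dimethoxybenzyl)-4-hydroxyoxolan-2-one | COc1cc([C@H]2OC(=O)[C@H](Cc3ccc(OC)c(OC)c3)[C@@]2(CO[Si](C)(C)C(C)(C)C)O)ccc1OCc1ccccc1 | intermediate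
11 | (3R,4S,5R)-5-[4-(benzyloxy)-3-methoxyphenyl]-4-{[(tert-butyldimethylsilyl)oxy]methyl}-3-(3,4-dimethoxybenzyl)oxolane-2,4-diol (lactol, both anomers at C4 of the core) | COc1cc([C@H]2OC(O)[C@H](Cc3ccc(OC)c(OC)c3)[C@@]2(CO[Si](C)(C)C(C)(C)C)O)ccc1OCc1ccccc1 | intermediate
12 | (2R,3S,4S)-2-[4-(benzyloxy)-3-methoxyphenyl]-3-{[(tert-butyldimethylsilyl)oxy]methyl}-4-(3,4-dimethoxybenzyl)oxolan-3-ol | COc1cc([C@H]2OC[C@H](Cc3ccc(OC)c(OC)c3)[C@@]2(CO[Si](C)(C)C(C)(C)C)O)ccc1OCc1ccccc1 | intermediate
13 | (2R,3S,4S)-3-{[(tert-butyldimethylsilyl)oxy]methyl}-4-(3,4-dimethoxybenzyl)-2-(4-hydroxy-3-methoxyphenyl)oxolan-3-ol | COc1cc([C@H]2OC[C@H](Cc3ccc(OC)c(OC)c3)[C@@]2(CO[Si](C)(C)C(C)(C)C)O)ccc1O | intermediate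
14 | 4-[(2R,3S,4S)-3-{[(tert-butyldimethylsilyl)oxy]methyl}-4-(3,4-dimethoxybenzyl)-3-hydroxyoxolan-2-yl]-2-methoxyphenyl acetate | COc1cc([C@H]2OC[C@H](Cc3ccc(OC)c(OC)c3)[C@@]2(CO[Si](C)(C)C(C)(C)C)O)ccc1OC(C)=O | intermediate
15 | 4-[(2R,3S,4S)-4-(3,4-dimethoxybenzyl)-3-hydroxy-3-(hydroxymethyl)oxolan-2-yl]-2-methoxyphenyl acetate | COc1cc([C@H]2OC[C@H](Cc3ccc(OC)c(OC)c3)[C@@]2(CO)O)ccc1OC(C)=O | intermediate
16 | 4-[(1S,2R,5R,6S)-6-(3,4-dimethoxyphenyl)-1-hydroxy-3,7-dioxabicyclo[3.3.0]octan-2-yl]-2-methoxyphenyl acetate | COc1cc([C@H]2OC[C@@H]3[C@@H](c4ccc(OC)c(OC)c4)OC[C@]23O)ccc1OC(C)=O | intermediate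
17 | (1S,2R,5R,6S)-2-(4-acetoxy-3-methoxyphenyl)-6-(3,4-dimethoxyphenyl)-3,7-dioxabicyclo[3.3.0]octan-1-yl acetate | COc1cc([C@H]2OC[C@@H]3[C@@H](c4ccc(OC)c(OC)c4)OC[C@]23OC(C)=O)ccc1OC(C)=O | intermediate
18 | (1S,2R,5R,6S)-6-(3,4-dimethoxyphenyl)-2-(4-hydroxy-3-methoxyphenyl)-3,7-dioxabicyclo[3.3.0]octan-1-yl acetate (CNP0107105.1) | COc1cc([C@H]2OC[C@@H]3[C@@H](c4ccc(OC)c(OC)c4)OC[C@]23OC(C)=O)ccc1O | target

## Step count and least certain steps

Total: 13 steps. Longest linear sequence: 13 steps (1 → 18; 2 enters in step 1 and 9 in step 6).

Step 11 (key step). The product 16 carries a dimethoxybenzylic ether C–H at C6, so a second hydride abstraction could consume product, while the alkylarene C–H of 15 may react slowly; the acidic hydroquinone could also epimerise C6 by re-ionisation. Fallback, setting out from 15 and returning at 16: the oxidation would be driven deliberately past the ether with DDQ (2.5 equiv) in wet CH2Cl2 to the C6 aryl ketone F1, which should exist largely as its cyclic hemiketal. The keto form would be reduced with NaBH4 and CeCl3·7H2O at low temperature to the benzylic alcohol F2; its C6 epimers do not matter. Ring B would then be closed by cyclodehydration with catalytic camphorsulfonic acid in CH2Cl2. This generates the same C6 cation by ionisation, and the C8 hydroxyl would trap it with the same facial preference.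

Step 4. The electron-rich benzylic epoxide could open through a free cation, or be opened by isopropanol or tartrate at the tetravalent titanium centre before the ester oxygen attacks; either would erode the configuration at C2 or the yield. Fallback, setting out from 3 and returning at 7: iBu2AlH would reduce only the conjugated ester of the aluminium carboxylate, and acidification would close the benzylidene lactone F3 (the structure also labelled A3). Epoxidation with the chiral dioxirane made from KHSO5 and the L-fructose-derived ketone (Shi epoxidation, enantiomeric catalyst series) would give the spiro-epoxy lactone F4 (the structure also labelled A2). Aqueous NaOH followed by mild acid would let the C4 carboxylate open the epoxide at C2 with inversion.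

Step 6. Facial selectivity may be poor if the CH2OSi arm shields its own face more than the alkoxide and the aryl shield theirs, and the aggregated dianion may alkylate slowly. Fallback, setting out from 8 and returning at 10: the dianion would be added to 3,4-dimethoxybenzaldehyde to give the aldol adduct F5. Mesylation of the benzylic hydroxyl would give F6, and elimination with DBU would give the benzylidene lactone F7. Hydrogenation with [Ir(cod)(py)(PCy3)]PF6, directed by the tertiary C1 hydroxyl, would deliver hydrogen to C5 from the hydroxyl face and so place the benzyl group trans to the hydroxyl.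

Step 7. BF3·OEt2 could ionise the benzylic C2–O3 bond, which would lead to ring opening and reductive loss of oxygen at C2 or to epimerisation; the silyl ether could also be lost. Fallback, setting out from 10 and returning at 12: LiBH4 would reduce the lactone to the triol F8. Selective tosylation of the primary C4 hydroxyl would give F9, and gentle warming in pyridine would close ring A by attack of the C2 hydroxyl on C4. The C2–O bond is never broken, so the configuration at C2 is retained.

Step 12. Acyl transfer to the hindered tertiary fusion alcohol may be slow, and forcing conditions could bring side reactions at the aryl acetate. Fallback, setting out from 16 and returning at 17: pyrrolidine would first remove the aryl acetate to give the phenol alcohol F10. Double deprotonation with LiN(SiMe3)2 (2.2 equiv) at −78 °C and quenching with Ac2O would then acylate the phenoxide and the tertiary alkoxide together.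

Further compounds

F1 | step 11 | C6 aryl ketone of 15 (in equilibrium with its cyclic hemiketal) | COc1cc([C@H]2OC[C@H](C(=O)c3ccc(OC)c(OC)c3)[C@@]2(CO)O)ccc1OC(C)=O
F2 | step 11 | C6 benzylic alcohol of 15 (both C6 epimers) | COc1cc([C@H]2OC[C@H](C(O)c3ccc(OC)c(OC)c3)[C@@]2(CO)O)ccc1OC(C)=O
F3 | step 4 | (4E)-4-{[4-(benzyloxy)-3-methoxyphenyl]methylidene}oxolan-2-one | O=C1C/C(=C\c2ccc(OCc3ccccc3)c(OC)c2)CO1
F4 | step 4 | (2S,3S)-2-[4-(benzyloxy)-3-methoxyphenyl]-1,5-dioxaspiro[2.4]heptan-6-one | COc1cc([C@@H]2O[C@@]23COC(=O)C3)ccc1OCc1ccccc1
F5 | step 6 | aldol adduct of 8 with 3,4-dimethoxybenzaldehyde (mixture at C5 and C6) | COc1cc([C@H]2OC(=O)C(C(O)c3ccc(OC)c(OC)c3)[C@@]2(CO[Si](C)(C)C(C)(C)C)O)ccc1OCc1ccccc1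
F6 | step 6 | C6 methanesulfonate of F5 | COc1cc([C@H]2OC(=O)C(C(OS(C)(=O)=O)c3ccc(OC)c(OC)c3)[C@@]2(CO[Si](C)(C)C(C)(C)C)O)ccc1OCc1ccccc1
F7 | step 6 | 3-(3,4-dimethoxybenzylidene) lactone derived from 8 (alkene geometry open) | COc1cc([C@H]2OC(=O)C(=Cc3ccc(OC)c(OC)c3)[C@@]2(CO[Si](C)(C)C(C)(C)C)O)ccc1OCc1ccccc1
F8 | step 7 | open-chain triol from reduction of 10 (C2, C1 and C4 hydroxyls free, O8 silylated) | COc1cc([C@@H](O)[C@@](O)(CO[Si](C)(C)C(C)(C)C)[C@H](CO)Cc2ccc(OC)c(OC)c2)ccc1OCc1ccccc1
F9 | step 7 | primary C4 p-toluenesulfonate of F8 | COc1cc([C@@H](O)[C@@](O)(CO[Si](C)(C)C(C)(C)C)[C@H](COS(=O)(=O)c2ccc(C)cc2)Cc2ccc(OC)c(OC)c2)ccc1OCc1ccccc1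
F10 | step 12 | (1S,2R,5R,6S)-6-(3,4-dimethoxyphenyl)-2-(4-hydroxy-3-methoxyphenyl)-3,7-dioxabicyclo[3.3.0]octan-1-ol | COc1cc([C@H]2OC[C@@H]3[C@@H](c4ccc(OC)c(OC)c4)OC[C@]23O)ccc1O
A1 | alternative 1 | (4S,5R)-5-[4-(benzyloxy)-3-methoxyphenyl]-4-hydroxy-4-(hydroxymethyl)oxolan-2-one | COc1cc([C@H]2OC(=O)C[C@@]2(CO)O)ccc1OCc1ccccc1
A2 | alternative 1 | (2S,3S)-2-[4-(benzyloxy)-3-methoxyphenyl]-1,5-dioxaspiro[2.4]heptan-6-one | COc1cc([C@@H]2O[C@@]23COC(=O)C3)ccc1OCc1ccccc1
A3 | alternative 1 | (4E)-4-{[4-(benzyloxy)-3-methoxyphenyl]methylidene}oxolan-2-one | O=C1C/C(=C\c2ccc(OCc3ccccc3)c(OC)c2)CO1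
A4 | alternative 2 | (1S,2R,5R,6S)-2-[4-(benzyloxy)-3-methoxyphenyl]-6-(3,4-dimethoxyphenyl)-3,7-dioxabicyclo[3.3.0]octan-1-ol | COc1cc([C@H]2OC[C@@H]3[C@@H](c4ccc(OC)c(OC)c4)OC[C@]23O)ccc1OCc1ccccc1
A5 | alternative 2 | (4R,8S,6Z)-4-[4-(benzyloxy)-3-methoxyphenyl]-8-(3,4-dimethoxyphenyl)-1,5-dioxacyclooct-6-en-3-one | COc1cc([C@H]2O/C=C\[C@@H](c3ccc(OC)c(OC)c3)OCC2=O)ccc1OCc1ccccc1
A6 | alternative 3 | (1S,2R,5R,6S)-2-[4-(benzyloxy)-3-methoxyphenyl]-1-[(tert-butyldimethylsilyl)oxy]-6-(3,4-dimethoxyphenyl)-3,7-dioxabicyclo[3.3.0]octan-4-one | COc1cc([C@H]2OC(=O)[C@@H]3[C@@H](c4ccc(OC)c(OC)c4)OC[C@]23O[Si](C)(C)C(C)(C)C)ccc1OCc1ccccc1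
A7 | alternative 3 | cis-fused 7-[4-(benzyloxy)-3-methoxyphenyl]-1-[(tert-butyldimethylsilyl)oxy]-4-(3,4-dimethoxyphenyl)-3-oxabicyclo[3.2.0]heptan-6-one | COc1cc([C@H]2C(=O)[C@@H]3[C@@H](c4ccc(OC)c(OC)c4)OC[C@]23O[Si](C)(C)C(C)(C)C)ccc1OCc1ccccc1
A8 | alternative 3 | (2S)-4-[(tert-butyldimethylsilyl)oxy]-2-(3,4-dimethoxyphenyl)-2,5-dihydrofuran | COc1ccc([C@@H]2C=C(O[Si](C)(C)C(C)(C)C)CO2)cc1OC
A9 | alternative 3 | 2-[4-(benzyloxy)-3-methoxyphenyl]ethen-1-one (aryl ketene) | O=C=Cc1ccc(OCc2ccccc2)c(OC)c1
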